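## Retrosynthetic overview

- **Feature (guaiane numbering).** Cycloheptene ring B (C1, C5–C10) is the two-carbon alkene C1=C10, with its methyl on C10, joined to the five-carbon run C5–C6–C7–C8–C9. The three carbons C2–C4 of ring A tie C1 to C5, which is the pattern of an alkyne tethered to a vinylcyclopropane.
- **Last disconnections.** First the C8–O acyl bond of the p-coumarate, then the C6–H and C7–H bonds (hydrogenation directed by the C8 hydroxyl). This leads back to a guaia-1(10),6-diene.
- **Key disconnection.** C1–C5 and C9–C10 are cut and C7–C9 is rejoined as a cyclopropane. Rings A and B are formed together in one rhodium-catalysed [5+2] step.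
- **Precursor.** It is cut at C5=C6 (Julia–Kocienski). One half is a sulfone whose C4 is set by auxiliary-controlled enolate methylation. The other half is a cyclopropanecarbaldehyde made by enantioselective vinylcarbenoid cyclopropanation of a silyl vinyl ether.
- **Stereochemical relay.** The chiral catalyst sets C7 and C8 of the cyclopropane, C7 passes its chirality to C5 in the key step, C8 is carried through, and the C8 hydroxyl then sets C7.

Key step: step 15

Numbering: guaiane labels are used throughout (C14 = methyl on C10, C15 = methyl on C4, C12 and C13 = methyls on C11).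

Assumption: the sense of induction of Rh2(R-DOSP)4 in step 10 is taken from its cyclopropanations of monosubstituted alkenes with aryl- and vinyldiazoacetates; if the vinyl ether responds in the opposite sense, Rh2(S-DOSP)4 is used and nothing else changes.

## Route

Step 1
Reactants: 1 hex-5-ynoic acid
Product: 3 hept-5-ynoic acid, via dilithiated hex-5-ynoate 2 (not isolated)
Conditions: n-BuLi (2.1 equiv), THF, −78 °C; DMPU, MeI (1.3 equiv), −78 °C → rt; 1 M HCl
Reagents that add atoms: iodomethane CI; n-butyllithium [Li]CCCC (lithium of 2 only)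
Why: Acetylide alkylation: two equivalents of n-BuLi remove the carboxylic and the alkyne proton, and only the carbon end of the dianion is methylated by MeI, the lithium carboxylate being too weak a nucleophile.

Step 2
Reactants: 3 hept-5-ynoic acid; 4 (4S)-4-benzyl-1,3-oxazolidin-2-one
Product: 6 (4S)-4-benzyl-3-(hept-5-ynoyl)-1,3-oxazolidin-2-one, via hept-5-ynoic pivalic anhydride 5 (not isolated)
Conditions: t-BuCOCl, Et3N, THF, −20 °C; then LiCl, 4, −20 °C → rt
Reagents that add atoms: pivaloyl chloride CC(C)(C)C(=O)Cl (atoms of 5 only)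
Why: N-Acylation through a mixed anhydride: the oxazolidinone, activated by LiCl and Et3N, attacks the unhindered heptynoyl carbonyl and not the tert-butyl-shielded pivaloyl carbonyl.

Step 3
Reactants: 6 (4S)-4-benzyl-3-(hept-5-ynoyl)-1,3-oxazolidin-2-one
Product: 8 (4S)-4-benzyl-3-[(2S)-2-methylhept-5-ynoyl]-1,3-oxazolidin-2-one, via sodium (Z)-imide enolate 7 (not isolated)
Conditions: NaN(SiMe3)2 (1.1 equiv), THF, −78 °C; MeI (5 equiv), −78 °C
Reagents that add atoms: iodomethane CI; sodium bis(trimethylsilyl)amide [Na+].C[Si](C)(C)[N-][Si](C)(C)C (sodium of 7 only)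
Why: Evans asymmetric alkylation: the sodium-chelated (Z)-enolate is shielded on the benzyl side, so the very reactive MeI enters from the other face and sets C4 as S, which avoids alkylating a propionate enolate with a homopropargylic halide, a reaction that is slow and prone to elimination.

Step 4
Reactants: 8 (4S)-4-benzyl-3-[(2S)-2-methylhept-5-ynoyl]-1,3-oxazolidin-2-one
Product: 9 (2S)-2-methylhept-5-yn-1-ol
Conditions: LiBH4, MeOH (1 equiv), Et2O, 0 °C
Reagents that add atoms: none
Why: Reductive removal of the auxiliary: LiBH4 attacks the more electrophilic exocyclic imide carbonyl and takes it to the primary alcohol without enolisation, so C4 is kept and the alkyne is untouched.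

Step 5
Reactants: 9 (2S)-2-methylhept-5-yn-1-ol
Product: 10 5-{[(2S)-2-methylhept-5-yn-1-yl]sulfanyl}-1-phenyl-1H-tetrazole
Conditions: 1-phenyl-1H-tetrazole-5-thiol, PPh3, DIAD, THF, 0 °C → rt
Reagents that add atoms: 1-phenyl-1H-tetrazole-5-thiol Sc1nnnn1-c1ccccc1
Why: Mitsunobu thioetherification: the acidic thiol displaces the phosphonium-activated primary oxygen by SN2 at C5, one carbon away from the C4 stereocentre.

Step 6
Reactants: 10 5-{[(2S)-2-methylhept-5-yn-1-yl]sulfanyl}-1-phenyl-1H-tetrazole
Product: 11 5-{[(2S)-2-methylhept-5-yn-1-yl]sulfonyl}-1-phenyl-1H-tetrazole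
Conditions: (NH4)6Mo7O24·4H2O (10 mol %), 30% aq H2O2, EtOH, 0 °C → rt
Reagents that add atoms: hydrogen peroxide OO
Why: Molybdate-catalysed peroxide oxidation takes the sulfide through the sulfoxide to the sulfone, while the tetrazole and the internal alkyne are inert to the peroxomolybdate.

Step 7
Reactants: 12 tetrahydrofuran
Product: 14 tert-butyldimethyl(vinyloxy)silane, via lithium ethenolate 13 (not isolated)
Conditions: n-BuLi (hexanes), THF (reactant and solvent), 0 → 35 °C; then TBSCl, DMPU, 0 °C → rt; distillation
Reagents that add atoms: tert-butyldimethylsilyl chloride CC(C)(C)[Si](C)(C)Cl; n-butyllithium [Li]CCCC (lithium of 13 only)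
Why: α-Lithiated tetrahydrofuran undergoes the known [3+2] cycloreversion to ethene and the lithium enolate of acetaldehyde, which the hard silyl chloride traps on oxygen.

Step 8
Reactants: 15 (E)-4-phenylbut-3-enoic acid (trans-styrylacetic acid)
Product: 16 methyl (E)-4-phenylbut-3-enoate
Conditions: MeOH, H2SO4 (cat.), reflux
Reagents that add atoms: methanol CO
Why: Fischer esterification, in which the alkene stays in place because it is already conjugated with the phenyl ring.

Step 9
Reactants: 16 methyl (E)-4-phenylbut-3-enoate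
Product: 17 methyl (E)-2-diazo-4-phenylbut-3-enoate
Conditions: 4-acetamidobenzenesulfonyl azide, DBU, MeCN, 0 °C → rt
Reagents that add atoms: 4-acetamidobenzenesulfonyl azide CC(=O)Nc1ccc(cc1)S(=O)(=O)N=[N+]=[N-]
Why: Regitz diazo transfer: DBU deprotonates the CH2 group that is both allylic and α to the ester, and the carbanion takes the terminal N2 unit of the sulfonyl azide.

Step 10
Reactants: 17 methyl (E)-2-diazo-4-phenylbut-3-enoate; 14 tert-butyldimethyl(vinyloxy)silane
Product: 18 methyl (1R,2S)-2-[(tert-butyldimethylsilyl)oxy]-1-[(E)-2-phenylethenyl]cyclopropane-1-carboxylate (OTBS cis to styryl, trans to the ester; ring C1 = C7, ring C2 = C8)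
Conditions: dirhodium tetrakis[(R)-N-(4-dodecylbenzenesulfonyl)prolinate], Rh2(R-DOSP)4 (1 mol %), 14 (5 equiv), pentane, −78 °C, slow addition of 17, → rt
Reagents that add atoms: none
Why: Enantioselective donor/acceptor (vinyl)carbenoid cyclopropanation of an electron-rich alkene: the concerted side-on approach places the alkene substituent (OTBS) cis to the donor styryl group and trans to the ester, the chiral prolinate catalyst selects the carbenoid face and so sets C7 (R) and C8 (S) together, and the substituted vinyl terminus with the non-polar solvent suppresses vinylogous attack.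

Step 11
Reactants: 18 methyl (1R,2S)-2-[(tert-butyldimethylsilyl)oxy]-1-[(E)-2-phenylethenyl]cyclopropane-1-carboxylate
Product: 20 2-{(1R,2S)-2-[(tert-butyldimethylsilyl)oxy]-1-[(E)-2-phenylethenyl]cyclopropyl}propan-2-ol, via cyclopropyl methyl ketone 19 (not isolated)
Conditions: MeLi (3.5 equiv), Et2O, −78 → 0 °C; pH 7 buffer
Reagents that add atoms: methyllithium [Li]C
Why: Double 1,2-addition of MeLi to the ester by way of the methyl ketone builds C11 with C12 and C13; the alkoxide lies trans to the siloxy group across the ring, so silyl migration is not expected, and loss of the acceptor ends the push–pull activation of the ring.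

Step 12
Reactants: 20 2-{(1R,2S)-2-[(tert-butyldimethylsilyl)oxy]-1-[(E)-2-phenylethenyl]cyclopropyl}propan-2-ol
Product: 21 the triethylsilyl ether of 20, (1R,2S)-2-(OTBS)-1-[(E)-styryl]-1-[2-(triethylsilyloxy)propan-2-yl]cyclopropane
Conditions: Et3SiOTf, 2,6-lutidine, CH2Cl2, −78 → 0 °C
Reagents that add atoms: triethylsilyl trifluoromethanesulfonate CC[Si](CC)(CC)OS(=O)(=O)C(F)(F)F
Why: A silyl triflate with a hindered pyridine base silylates even a crowded tertiary alcohol at low temperature, and the excess base keeps the medium free of the acid that would fragment the siloxycyclopropyl carbinol.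

Step 13
Reactants: 21 (1R,2S)-2-(OTBS)-1-[(E)-styryl]-1-[2-(triethylsilyloxy)propan-2-yl]cyclopropane
Product: 23 (1R,2S)-2-[(tert-butyldimethylsilyl)oxy]-1-{2-[(triethylsilyl)oxy]propan-2-yl}cyclopropane-1-carbaldehyde (CHO cis to OTBS), via secondary ozonide 22 (not isolated)
Conditions: O3, CH2Cl2, −78 °C; then PPh3, −78 °C → rt; used without delay
Reagents that add atoms: ozone [O-][O+]=O
Why: Ozonolysis (Criegee sequence, reductive work-up) cleaves the only C=C bond and unmasks the formyl carbon C6, while the silyl ethers and the cyclopropane are inert and the quaternary C7 cannot epimerise.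

Step 14
Reactants: 11 5-{[(2S)-2-methylhept-5-yn-1-yl]sulfonyl}-1-phenyl-1H-tetrazole; 23 (1R,2S)-2-[(tert-butyldimethylsilyl)oxy]-1-{2-[(triethylsilyl)oxy]propan-2-yl}cyclopropane-1-carbaldehyde
Product: 25 (1R,2S)-2-[(tert-butyldimethylsilyl)oxy]-1-[(1E,3S)-3-methyloct-1-en-6-yn-1-yl]-1-{2-[(triethylsilyl)oxy]propan-2-yl}cyclopropane (guaiane labels 4S,7R,8S; OTBS cis to the alkenyl chain), via potassium sulfonyl carbanion 24 (not isolated)
Conditions: KN(SiMe3)2, THF, −78 °C; then 23, −78 °C → rt
Reagents that add atoms: potassium bis(trimethylsilyl)amide [K+].C[Si](C)(C)[N-][Si](C)(C)C (potassium of 24 only)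
Why: Julia–Kocienski olefination: the metalated tetrazolyl sulfone adds to the non-enolisable aldehyde, and Smiles rearrangement with loss of SO2 and the tetrazolone gives the C5=C6 alkene, (E) being favoured by the potassium counter-ion and the α-quaternary aldehyde, while β-silyloxy aldehydes are routine partners and C4, C7 and C8 are not touched.

Step 15
Reactants: 25 (4S,7R,8S)-alkyne-tethered siloxy vinylcyclopropane
Product: 26 (4S,5R,8S)-8-[(tert-butyldimethylsilyl)oxy]-11-[(triethylsilyl)oxy]guaia-1(10),6-diene (H5 cis to H4 and cis to the C8 oxygen; the descriptor of C5 is R here only because C6 is sp2)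
Conditions: [Rh(CO)2Cl]2 (5 mol %), toluene (0.02 M), 90 °C, Ar
Reagents that add atoms: none
Why: Monovalent rhodium binds the alkyne and C5=C6, opens the C7–C9 bond of the s-cis vinylcyclopropane to a trivalent σ-alkyl/π-allyl rhodacyclohexene, inserts the alkyne into the Rh–C5 bond and reductively eliminates C9–C10. The closest known reaction is the intramolecular [5+2] cycloaddition of alkyne-tethered vinylcyclopropanes, established for methyl-capped alkynes, all-carbon tethers and 1-alkyl- or cis-2-substituted cyclopropanes. Ring A closes in the migratory insertion as a five-membered ring (C1–C5, exo with respect to the C2–C4 tether), and ring B closes as the seven-membered ring in the reductive elimination from the eight-membered rhodacycle (C9–C10). C5, the only new stereocentre, is set by chirality transfer and not by a ligand: the metal must sit on the alkene face toward which the breaking C7–C9 bond points while C8 lies syn to C5 (required for the cis C6=C7 bond), so the R configuration of C7 fixes the face on which C1 arrives, and with the (E)-alkene (H5 inside) and the siloxy group cis to the chain (also inside) H5 and O8 end on the same face of ring B, as in the target. C8 keeps its four bonds and is retained, C7 becomes planar, and the C4 methyl is a spectator that must lie near the C5=C6 plane beside H6, a mild allylic strain that can lower the rate but cannot turn the face. The step needs cleavage of C7–C9 in preference to C7–C8 and C8–C9: C9 is the unsubstituted carbon that [Rh(CO)2Cl]2 is known to choose, the rotamer needed for C7–C8 cleavage would point the cis siloxy group at the metal, C8–C9 is not aligned with the coordinated alkene, and the bulky C7 substituent populates the reactive s-cis rotamer.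

Step 16
Reactants: 26 (4S,5R,8S)-8-(OTBS)-11-(OTES)-guaia-1(10),6-diene
Product: 27 (4S,5R,8S)-guaia-1(10),6-diene-8,11-diol
Conditions: Bu4NF (4 equiv), THF, rt → 45 °C
Reagents that add atoms: none
Why: Fluoride cleaves both Si–O bonds; a triethylsilyl ether cannot be kept while a tert-butyldimethylsilyl ether is removed, so no selectivity is asked for here and the secondary/tertiary difference of the two hydroxyls is used later instead.

Step 17
Reactants: 27 (4S,5R,8S)-guaia-1(10),6-diene-8,11-diol
Product: 28 (4S,5S,7S,8S)-guai-1(10)-ene-8,11-diol (H7 cis to the C8 hydroxyl; hydroxyisopropyl group trans to it)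
Conditions: [Ir(cod)(PCy3)(py)]PF6 (5 mol %), H2 (1 atm), CH2Cl2, 0 °C → rt, stopped after one equivalent of H2
Reagents that add atoms: none
Why: Hydroxyl-directed hydrogenation: the cationic iridium dihydride binds the C8 hydroxyl (pseudo-axial to avoid allylic strain with the C7 substituent, with the C11 hydroxyl held on the same face by a hydrogen bond) and delivers H2 syn to it across the trisubstituted C6=C7, so H7 lands cis to O8 and C7 becomes S, while the more crowded tetrasubstituted C1=C10 alkene should react more slowly.

Step 18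
Reactants: 29 p-coumaric acid
Product: 31 (E)-3-{4-[(tert-butyldimethylsilyl)oxy]phenyl}prop-2-enoic acid, via bis-silylated coumarate 30 (not isolated)
Conditions: TBSCl (2.5 equiv), imidazole, DMF, rt; then AcOH/THF/H2O, rt
Reagents that add atoms: tert-butyldimethylsilyl chloride CC(C)(C)[Si](C)(C)Cl
Why: Silylation of phenol and acid followed by hydrolysis of the far more labile silyl ester leaves the phenol masked and the acid free.

Step 19
Reactants: 28 (4S,5S,7S,8S)-guai-1(10)-ene-8,11-diol; 31 (E)-3-{4-[(tert-butyldimethylsilyl)oxy]phenyl}prop-2-enoic acid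
Product: 32 (4S,5S,7S,8S)-11-hydroxyguai-1(10)-en-8-yl (E)-3-{4-[(tert-butyldimethylsilyl)oxy]phenyl}prop-2-enoate
Conditions: DCC, DMAP (cat.), CH2Cl2, 0 °C → rt
Reagents that add atoms: none
Why: Steglich esterification: DMAP passes the activated acyl group to the secondary C8 hydroxyl while the tertiary C11 hydroxyl is too hindered to react, and the C8–O bond is not broken, so the configuration is kept.

Step 20
Reactants: 32 (4S,5S,7S,8S)-11-hydroxyguai-1(10)-en-8-yl (E)-3-{4-[(tert-butyldimethylsilyl)oxy]phenyl}prop-2-enoate
Product: 33 (4S,5S,7S,8S)-11-hydroxyguai-1(10)-en-8-yl (E)-3-(4-hydroxyphenyl)prop-2-enoate (CNP0403230.1)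
Conditions: Bu4NF (1.1 equiv), AcOH (1.1 equiv), THF, 0 °C
Reagents that add atoms: none
Why: Aryl silyl ethers are the most fluoride-labile silyl ethers because phenoxide is a good leaving group, and the acetic acid buffer keeps the cinnamate ester from being cleaved or moved to the C11 hydroxyl.

## Compound list

1 | hex-5-ynoic acid | C#CCCCC(=O)O | starting material
2 | dilithiated hex-5-ynoate (carboxylate and acetylide) | [Li+].[Li+].[C-]#CCCCC(=O)[O-] | intermediate
3 | hept-5-ynoic acid | CC#CCCCC(=O)O | intermediate
4 | (4S)-4-benzyl-1,3-oxazolidin-2-one | O=C1N[C@@H](Cc2ccccc2)CO1 | starting material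
5 | hept-5-ynoic pivalic anhydride | CC#CCCCC(=O)OC(=O)C(C)(C)C | intermediate
6 | (4S)-4-benzyl-3-(hept-5-ynoyl)-1,3-oxazolidin-2-one | CC#CCCCC(=O)N1[C@@H](Cc2ccccc2)COC1=O | intermediate
7 | sodium (Z)-enolate of 6 | [Na+].CC#CCC/C=C(\[O-])N1[C@@H](Cc2ccccc2)COC1=O | intermediate
8 | (4S)-4-benzyl-3-[(2S)-2-methylhept-5-ynoyl]-1,3-oxazolidin-2-one | CC#CCC[C@H](C)C(=O)N1[C@@H](Cc2ccccc2)COC1=O | intermediate
9 | (2S)-2-methylhept-5-yn-1-ol | CC#CCC[C@H](C)CO | intermediate
10 | 5-{[(2S)-2-methylhept-5-yn-1-yl]sulfanyl}-1-phenyl-1H-tetrazole | CC#CCC[C@H](C)CSc1nnnn1-c1ccccc1 | intermediate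
11 | 5-{[(2S)-2-methylhept-5-yn-1-yl]sulfonyl}-1-phenyl-1H-tetrazole | CC#CCC[C@H](C)CS(=O)(=O)c1nnnn1-c1ccccc1 | intermediate
12 | tetrahydrofuran | C1CCOC1 | starting material
13 | lithium ethenolate | [Li+].[O-]C=C | intermediate
14 | tert-butyldimethyl(vinyloxy)silane | C=CO[Si](C)(C)C(C)(C)C | intermediate
15 | (E)-4-phenylbut-3-enoic acid | OC(=O)C/C=C/c1ccccc1 | starting material
16 | methyl (E)-4-phenylbut-3-enoate | COC(=O)C/C=C/c1ccccc1 | intermediate
17 | methyl (E)-2-diazo-4-phenylbut-3-enoate | COC(=O)C(=[N+]=[N-])/C=C/c1ccccc1 | intermediate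
18 | methyl (1R,2S)-2-(OTBS)-1-[(E)-styryl]cyclopropane-1-carboxylate | c1ccccc1/C=C/[C@]2(C(=O)OC)C[C@@H]2O[Si](C)(C)C(C)(C)C | intermediate
19 | 1-{(1R,2S)-2-(OTBS)-1-[(E)-styryl]cyclopropyl}ethan-1-one | c1ccccc1/C=C/[C@]2(C(C)=O)C[C@@H]2O[Si](C)(C)C(C)(C)C | intermediate
20 | 2-{(1R,2S)-2-(OTBS)-1-[(E)-styryl]cyclopropyl}propan-2-ol | c1ccccc1/C=C/[C@]2(C(C)(C)O)C[C@@H]2O[Si](C)(C)C(C)(C)C | intermediate
21 | triethylsilyl ether of 20 | c1ccccc1/C=C/[C@]2(C(C)(C)O[Si](CC)(CC)CC)C[C@@H]2O[Si](C)(C)C(C)(C)C | intermediate
22 | secondary ozonide of 21 (1,2,4-trioxolane, ozonide carbons unassigned) | c1ccccc1C2OOC(O2)[C@]3(C(C)(C)O[Si](CC)(CC)CC)C[C@@H]3O[Si](C)(C)C(C)(C)C | intermediate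
23 | (1R,2S)-2-(OTBS)-1-[2-(OTES)propan-2-yl]cyclopropane-1-carbaldehyde | O=C[C@]1(C(C)(C)O[Si](CC)(CC)CC)C[C@@H]1O[Si](C)(C)C(C)(C)C | intermediate
24 | potassium carbanion of sulfone 11 | [K+].CC#CCC[C@H](C)[CH-]S(=O)(=O)c1nnnn1-c1ccccc1 | intermediate
25 | (4S,7R,8S)-alkyne-tethered siloxy vinylcyclopropane (key-step precursor) | CC#CCC[C@H](C)/C=C/[C@]1(C(C)(C)O[Si](CC)(CC)CC)C[C@@H]1O[Si](C)(C)C(C)(C)C | intermediate
26 | (4S,5R,8S)-8-(OTBS)-11-(OTES)-guaia-1(10),6-diene (key-step product) | CC1=C2CC[C@H](C)[C@@H]2C=C(C(C)(C)O[Si](CC)(CC)CC)[C@@H](O[Si](C)(C)C(C)(C)C)C1 | intermediate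
27 | (4S,5R,8S)-guaia-1(10),6-diene-8,11-diol | CC1=C2CC[C@H](C)[C@@H]2C=C(C(C)(C)O)[C@@H](O)C1 | intermediate
28 | (4S,5S,7S,8S)-guai-1(10)-ene-8,11-diol | CC1=C2CC[C@H](C)[C@@H]2C[C@H](C(C)(C)O)[C@@H](O)C1 | intermediate
29 | p-coumaric acid | OC(=O)/C=C/c1ccc(O)cc1 | starting material
30 | tert-butyldimethylsilyl (E)-3-[4-(OTBS)phenyl]prop-2-enoate | CC(C)(C)[Si](C)(C)OC(=O)/C=C/c1ccc(O[Si](C)(C)C(C)(C)C)cc1 | intermediate
31 | (E)-3-[4-(OTBS)phenyl]prop-2-enoic acid | OC(=O)/C=C/c1ccc(O[Si](C)(C)C(C)(C)C)cc1 | intermediate
32 | O-TBS-protected target ester | CC1=C2CC[C@H](C)[C@@H]2C[C@H](C(C)(C)O)[C@@H](OC(=O)/C=C/c2ccc(O[Si](C)(C)C(C)(C)C)cc2)C1 | intermediate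
33 | CNP0403230.1 | CC1=C2CC[C@H](C)[C@@H]2C[C@H](C(C)(C)O)[C@@H](OC(=O)/C=C/c2ccc(O)cc2)C1 | target

## Step count and risks

Total step count: 20.

Longest linear sequence: 12 steps (8, 9, 10, 11, 12, 13, 14, 15, 16, 17, 19, 20). The line through steps 1–6 is equally long.

**Step 15 (key step).**
- *What may go wrong.* Rhodium may insert into the oxygen-bearing C7–C8 bond. The metal may isomerise the siloxycyclopropane through C8–C9. Turnover may be slow because the cis siloxy group crowds the s-cis rotamer and the C4 methyl sits in its less favourable allylic position. On long heating the skipped diene may drift into conjugation.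
- *Fallback.* It sets out from 25 and comes back at 26 with no new compound (F0). The oxidative-addition manifold is left for the ruthenium-catalysed cycloisomerisation with [CpRu(MeCN)3]PF6 (10 mol %) in acetone at room temperature.
- *Why it differs.* Alkyne and alkene are first coupled oxidatively to a ruthenacyclopentene, so ring A closes before the three-membered ring is touched. The cyclopropane is then opened by β-carbon elimination, followed by reductive elimination. The bond choice is made in a different elementary step and about 70 °C lower. C7 carries no hydrogen, so the competing β-hydride elimination to an Alder-ene diene is not available.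

**Step 17.**
- *What may go wrong.* The C11 hydroxyl may compete as a second directing group, which would erode facial selectivity. C1=C10 may be over-reduced. The acidic iridium hydride may ionise the tertiary allylic alcohol.
- *Fallback.* It sets out from 27 and comes back at 28 with no new compound (F0). Coordination-directed hydrogenation is replaced by radical hydrogen-atom-transfer hydrogenation with Mn(dpm)3 (cat.), PhSiH3 and t-BuOOH in i-PrOH at room temperature.
- *Why it differs.* A hydrogen atom adds to C6 of the trisubstituted alkene. The tertiary C7 radical should be quenched so that the bulky C7 substituent and the C8 oxygen both become pseudo-equatorial, which is the more stable trans arrangement, independent of any metal–hydroxyl contact. The tetrasubstituted alkene accepts a hydrogen atom more slowly.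

**Step 14.**
- *What may go wrong.* Addition to the crowded aldehyde may be slow. A silyl group may migrate to the intermediate alkoxide before the Smiles rearrangement. The E selectivity may erode. The donor–acceptor cyclopropanecarbaldehyde may open on handling.
- *Fallback.* It sets out from 9 (with 14) and comes back at 25. The alkene is made before the cyclopropane, so no cyclopropyl aldehyde is needed and steps 5, 6, 8, 9 and 10–14 drop out.
- *Sequence.* Dess–Martin oxidation of 9 gives (2S)-2-methylhept-5-ynal F1. Takai olefination (CrCl2, CHI3, THF, 0 °C) gives (1E,3S)-1-iodo-3-methyloct-1-en-6-yne F2. Pd(PPh3)4-catalysed coupling of the vinyl iodide with ethyl diazoacetate (Et3N, Bu4NBr, MeCN, rt) gives ethyl (3E,5S)-2-diazo-5-methyldec-3-en-8-ynoate F3. Cyclopropanation of 14 with Rh2(R-DOSP)4 in pentane, with the same cis-selective and face-selective carbenoid addition as in step 10, gives ethyl (1R,2S)-2-(OTBS)-1-[(1E,3S)-3-methyloct-1-en-6-yn-1-yl]cyclopropane-1-carboxylate F4; the internal alkyne is far less reactive than the vinyl ether. MeLi gives the tertiary alcohol 2-{(1R,2S)-2-(OTBS)-1-[(1E,3S)-3-methyloct-1-en-6-yn-1-yl]cyclopropyl}propan-2-ol F5. Et3SiOTf with 2,6-lutidine then gives 25.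

## Further compounds

F0 | step 15 | none | none
F0 | step 17 | none | none
F1 | step 14 | (2S)-2-methylhept-5-ynal | CC#CCC[C@H](C)C=O
F2 | step 14 | (1E,3S)-1-iodo-3-methyloct-1-en-6-yne | CC#CCC[C@H](C)/C=C/I
F3 | step 14 | ethyl (3E,5S)-2-diazo-5-methyldec-3-en-8-ynoate | CC#CCC[C@H](C)/C=C/C(=[N+]=[N-])C(=O)OCC
F4 | step 14 | ethyl (1R,2S)-2-(OTBS)-1-[(1E,3S)-3-methyloct-1-en-6-yn-1-yl]cyclopropane-1-carboxylate | CC#CCC[C@H](C)/C=C/[C@]1(C(=O)OCC)C[C@@H]1O[Si](C)(C)C(C)(C)C
F5 | step 14 | 2-{(1R,2S)-2-(OTBS)-1-[(1E,3S)-3-methyloct-1-en-6-yn-1-yl]cyclopropyl}propan-2-ol | CC#CCC[C@H](C)/C=C/[C@]1(C(C)(C)O)C[C@@H]1O[Si](C)(C)C(C)(C)C
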